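Readings and results are simulated for an exercise, and the scatter is random.

Time was the axis I read first. Both earlier runs slowed hard without stopping, so I looked for what stayed nearly constant as the clock ran on.

| setting | summer | spring | red | grey | violet |
|---|---|---|---|---|---|
| electrophile | 0.011 M | 0.011 M | 0.011 M | 0.011 M | 0.011 M |
| free base | 0.039 M | 0.040 M | 0.0330 M | 0.0560 M | 0.0430 M |
| protonated nucleophile | 0.011 M | 0.011 M | 0.0110 M | 0.0110 M | 0.0110 M |
| protic impurity | 0.011 M | 0.011 M | 0.0110 M | 0.0110 M | 0.0110 M |
| remark | run made earlier | run made earlier |  |  |  |
| time |  |  | 12 min | 12 min | 12 min |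

| run | time / min | electrophile / % | product / % |
|---|---|---|---|
| summer | 0.833 | 81.9 | 18.2 |
| summer | 2.00 | 75.0 | 26.3 |
| summer | 4.00 | 70.3 | 30.9 |
| summer | 6.00 | 68.3 | 33.7 |
| spring | 0.500 | 85.9 | 16.1 |
| spring | 1.00 | 79.9 | 18.4 |
| spring | 2.50 | 71.9 | 27.8 |
| spring | 6.00 | 67.4 | 33.2 |

(readings scatter by 1 percentage point)

* part of the electrophile that has reacted at the end, red
* part of the electrophile that has reacted at the end, grey
* part of the electrophile that has reacted at the end, violet
* what raising the concentration of free base from its lowest to its highest value here does to the part of the electrophile that has reacted (changes below 5 percentage points count as none) (it falls / it rises / no change)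

- the numbers in the tables scatter by 1 percentage point (one standard deviation)
- steps thought possible: electrophile + nucleophile -> acid set free + product; nucleophile + acid set free <-> protonated nucleophile; acid set free + free base <-> salt of the base; nucleophile + protic impurity -> quenched reagent; 2 free base -> homo dimer; free base <-> dormant form

The bench rule for such a creeping reaction is equal gains for equal doublings of time, so I took the product readings from the late part of each run:

summer, 2.00 min to 6.00 min: 4.7 percentage points per doubling

spring, 2.50 min to 6.00 min: 4.3 points per doubling

Their mean, 4.5 points, was the quantity I carried: the gain per doubling, the fraction of the charged electrophile that reacts each time the elapsed time doubles.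

The rule has a border. Between 0.833 min and 2.00 min the summer run gained 6.4 points per doubling, 1.42 times the carried reading, so I used the rule only after 2.00 min. Grey also held 1.40 times the free base of the spring run, a charge that neither run had tried, so my reckoning had no term for free base.

The four readings at 6.00 min gave a mean reacted fraction of 32.8%. One doubling to 12 min then gave:

32.8% + 4.5 points = 37.3%

The forecast was lower than my reckoning: 35.5% for red, 36% for violet, 36.5% for grey, and no change. Its ground on free base was: “This split is a rate ratio, so it does not depend on base level when base is in excess.”

The flask gave 36.4% in red, 37.5% in violet and 38.5% in grey, a change of 2.1 points across the free base charges, below the 5 points that counts, so no change. At 12 min free base stood at 2.30%, 1.89% and 1.53% of its charge in those flasks, less than the electrophile left in each. The gain per doubling carried red to 51.3% at 120 min, where the flask gave 49.8%. It carried grey to 53.4%, where the flask gave 51.1%.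

    electrophile + nucleophile → acid set free + product (k = 14.0 M⁻¹ s⁻¹)
    nucleophile + acid set free ⇌ protonated nucleophile, settled at all times (K = 4.60 × 10⁵ M⁻¹)
    acid set free + free base ⇌ salt of the base (K = 7200 M⁻¹, k = 120 M⁻¹ s⁻¹)
    nucleophile + protic impurity → quenched reagent (k = 4.50 M⁻¹ s⁻¹)
    2 free base → homo dimer (k = 0.700 M⁻¹ s⁻¹)
    free base ⇌ dormant form (K = 0.220, k = 0.0160 s⁻¹)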